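Count the takers.

| flask | electrophile | nucleophile | free base | protic impurity | remark | time |
|---|---|---|---|---|---|---|
| teal | 13 mM | 18 mM | 60 mM | 20 mM | run made earlier |  |
| red | 30 mM | 18 mM | 60 mM | 20 mM | run made earlier |  |
| flask | 20 mM | 18.0 mM | 60.0 mM | 20.0 mM |  | 12 min |

| run | time / min | electrophile / % | product / % |
|---|---|---|---|
| teal | 4.00 | 6.4 | 57.7 |
| teal | 8.00 | 0 | 60.3 |
| teal | 10.0 | 0.8 | 62.9 |
| teal | 15.0 | 0 | 63.3 |
| red | 1.00 | 54.8 | 26.6 |
| red | 2.50 | 28.5 | 38.2 |
| red | 6.00 | 13.1 | 48.1 |
| red | 15.0 | 3.4 | 53.3 |

(each reading ± 1 percentage point)
- part of the electrophile that has reacted at 12 min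
- share of the unused nucleophile that is free and not bound as protonated nucleophile, at 12 min
- in percentages every species weighs as the electrophile in it: one homo dimer counts as two
- on the list of suspects stand: electrophile + nucleophile -> acid set free + product; acid set free -> by-product carried off; electrophile + protic impurity -> quenched substrate; 2 electrophile -> homo dimer; acid set free + free base <-> salt of the base; nucleophile + acid set free <-> protonated nucleophile
- the earlier runs do not show how much of nucleophile is bound; that part of a forecast is a guess

1. The suspects use electrophile one for one with nucleophile or protic impurity, apart from the homo dimer, which I set aside. I call those two the takers. In this flask 18.0 mM is the surplus, charged takers minus charged electrophile, and it holds while electrophile reacts. Electrophile is therefore the limiting reagent here.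

2. I treat the takers as one reagent: rate = g × electrophile × takers, with takers = electrophile + surplus. Then electrophile/takers falls as exp(−g × surplus × time).

3. The teal run has a surplus of 25.0 mM, and its reading at 4.00 min gives g = 0.394 M⁻¹ s⁻¹. The red run has a surplus of 8.00 mM, and its readings from 6.00 min to 15.0 min give a smaller g, 0.248 M⁻¹ s⁻¹.

4. With the red g, my estimate for this flask is 1.96% of its electrophile left at 12 min.

5. That g is the weak link. The teal run made more product than loss from less nucleophile than impurity, so nucleophile looks the quicker taker, and g should sag as it is used. This flask's surplus lies between the two runs, so I take the mean g, 0.321 M⁻¹ s⁻¹. That gives 99.3% reacted, my figure. The free share I cannot read from the runs.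

6. The forecast says 98.5% reacted and 80% free, and of the free share it says: “this is a guess”.

7. The flask gives 99.7% reacted and 94.9% free, 15 percentage points above the forecast.

    electrophile + nucleophile → acid set free + product (k = 0.690 M⁻¹ s⁻¹)
    acid set free → by-product carried off (k = 0.00210 s⁻¹)
    electrophile + protic impurity → quenched substrate (k = 0.270 M⁻¹ s⁻¹)
    2 electrophile → homo dimer (k = 2.00 × 10⁻⁴ M⁻¹ s⁻¹)
    acid set free + free base ⇌ salt of the base (K = 23000 M⁻¹, k = 9.80 M⁻¹ s⁻¹)
    nucleophile + acid set free ⇌ protonated nucleophile, settled at all times (K = 4900 M⁻¹)

In this flask at 12.0 min, free nucleophile, protonated nucleophile and protic impurity together stand at 18.1 mM, close to the surplus, and 0.323 mM of that is bound. A neighbouring flask charged with 80 mM of electrophile has a negative surplus: its takers fall short by 42.0 mM, which is 52.5% of its charge. At 12.0 min that neighbour holds nucleophile at 0% and protic impurity at 0.0171% of their own charges, and electrophile at 51.8% of its charge.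

The earlier runs and the new flask are calculated with made-up constants, and the scatter is random.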